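Remark on the chemistry: the two sp3 stereocentres that appear in compounds 6 to 12 are erased in step 6, so 6 is used as the racemate and 8 to 12 as diastereomer mixtures. Acid chloride 7 is taken as a purchased, storable reagent.

## Analysis of the target

Target 18 joins two heteroaromatic units through one CH2 group: a 1H-indole (benzene ring A, pyrrole ring B) and a fully substituted 1-hydroxypyrazin-2(1H)-one (ring C: N1–OH, C2=O, C3–CH3, N4, C5–OCH3, C6–CH2). The CH2 links indole C3 to pyrazinone C6. Indole C7, the benzene carbon next to C7a and N1, carries a 3-methylbut-2-enyl (prenyl) group, while indole N1–H and C2–H are free. There is no stereocentre and no alkene geometry to set; ring C is formally the N-hydroxylated, O-methylated and dehydrogenated diketopiperazine of a 7-prenyltryptophan and alanine. The sensitive groups are the cyclic hydroxamic acid (acidic, strongly chelating, reducible N–O bond), the prenyl alkene (hydrogenation; acid gives a tertiary cation that can cyclise onto indole N1), the electron-rich indole (oxidants) and the lactim-type methyl ether. The first difficulty is ring C: N1 and N4, and likewise O2 and O5, sit in almost the same surroundings, so oxidation or methylation of a preformed ring cannot tell them apart. The second difficulty is the indole: C7 is the position of ring A least accessible to electrophiles or metalation when N1 is free, so a 3,7-disubstituted indole made from indole itself needs a detour. The feature used here is that, seen from ring B, the groups on C3 and C7 are simply the substituent of an alkyne carbon and the ortho substituent of an aniline. Forming the bonds C3–C3a and N1–C2 in one operation therefore places both groups without any chemistry at C7.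

## Retrosynthetic reasoning

18 from 17. The last operation should only remove silicon. In 17 the hydroxamate oxygen carries a 2-(trimethylsilyl)ethyl group and indole C2 a trimethylsilyl group; both leave under one fluoride treatment. The O-protecting group is needed because a free N–OH would bind palladium in the key step. It is chosen so that the end-game needs no acid, hydrogen or oxidant in the presence of prenyl, indole and the N–O bond.

17 from 13 and 16 (key disconnection). Ring B is cut at C3–C3a and at N1–C2. This returns an o-bromoaniline, 16, whose second ortho substituent is already the prenyl group, and an internal alkyne, 13, that carries the complete, protected ring C on its propargylic carbon. The forward reaction is a palladium-catalysed heteroannulation that has to join the two halves, build the pyrrole ring and fix the 3,7-pattern. The C-silyl group of 13 has to steer the alkyne insertion so that the CH2–pyrazinone ends on C3. The cut is placed here and not at the CH2–indole or CH2–pyrazinone bond because those cuts leave a 7-prenylindole to be made separately. Here, both precursors are much simpler than the product, and the union is convergent.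

16 from 14 and 15. The aryl–prenyl bond is cut. The dihalide 14 offers iodine for this coupling and keeps bromine for the annulation, so one chemoselective Stille coupling suffices.

13 from 12, and 12 from 10. The aromatic ring C is traced back to its 3,6-dihydro form 12 (loss of the hydrogens on C3 and C6 in the forward direction), and the C5–OCH3 lactim ether to the lactam of diketopiperazine 10. Because N1 of 10 already bears oxygen and has no N–H, only the N4–H/C5=O lactam can become a neutral lactim ether. This settles both the N1/N4 and the O2/O5 question without any selective oxidation of a ring nitrogen.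

10 from 8, and 8 from 6 and 7. The ring is opened at the N4–C5 amide bond (lactamisation of the liberated amine onto the ethyl ester, via 9) and then at the N1–C2 amide bond (acylation of the N-alkoxyamine 6 with the alanine-derived acid chloride 7). The N–O bond is thus present from the start and is never made by oxidation.

6 from 3 and 4, and 3 from 1 and 2. The Cα–Cβ bond of the N-alkoxy amino ester is cut: a silyl-capped propargyl unit from 4 (as the zinc reagent 5) adds to the C=N bond of glyoxylate oxime ether 3. The oxime ether comes from aldehyde 1 and the O-protected hydroxylamine 2, which brings in the N–O bond and its protecting group in one piece.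

## Alternatives that were turned down

Alternative 1: The textbook route reads ring C as an oxidised diketopiperazine, cuts its two amide bonds and takes the indole from a preformed 7-substituted indole.
- Forward sequence: 7-(3-methylbut-2-en-1-yl)-1H-indole A1 would be converted into its Mannich base A2. Quaternisation, alkylation of a glycine enolate equivalent and conversion of the amino group into an N-alkoxyamino group would give the tryptophan ester A3. Acylation with an alanine unit and lactamisation, the key step, would give diketopiperazine A4, followed by lactim ether formation and dehydrogenation as in steps 5 and 6.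
- Why turned down: A1 is not a simple starting material. Electrophiles attack indole C3 and bases metalate C2, so the C7 prenyl group needs reduction of ring B, N-alkylation with a tertiary allyl group, an aza-Claisen shift and re-oxidation, four to five steps before the route begins. The N–O bond would have to be made by oxidising an amine while the indole C2=C3 bond and the trisubstituted alkene are present, and both react with the same oxidants. The later dehydrogenation would have to be run on a 3-alkylindole, whose CH2 is itself a hydride donor towards quinones. The sequence is fully linear and roughly twice as long.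

Alternative 2: Ring C is cut at N1–C6 and N4–C5 and made by the classical one-flask condensation of an α-amino hydroxamic acid with a 1,2-dicarbonyl compound.
- Forward key step: double condensation of (S)-2-amino-N-hydroxypropanamide A5 with methyl 3-[7-(3-methylbut-2-en-1-yl)-1H-indol-3-yl]-2-oxopropanoate A6 (itself made from A1).
- Why turned down: the inherent chemoselectivity runs against the target. The primary amine of A5 is the better nucleophile and the ketone of A6 the better electrophile, so N4 would bond to the carbon carrying the CH2–indole, and the hydroxamate N–H would be left to acylate with the ester. The product would be the N-hydroxy imide A7, with the indolylmethyl group on C5 and a carbonyl on C6. This is a constitutional isomer of the required ring with no path to the C5 methoxy group. A6 is also an enolisable, air-sensitive indolylpyruvate and still needs A1.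

Alternative 3: The C7–prenyl bond is cut last, as the prenyl transferase of the presumed biosynthesis does.
- Forward key step: the prenyl-free compound A8 would be borylated at indole C7 under iridium catalysis with N–H direction (through C2/C7 diborylation and C2 protodeborylation) to give boronate A9, which would be cross-coupled with a prenyl electrophile.
- Why turned down: it adds three to four operations on the most advanced material. Pyrazinone N4 and C2=O compete with the indole N–H as directing groups for iridium. A 3-alkylindole is borylated at C2 before C7, which forces a correcting step. The allyl coupling of A9 can also deliver the branched 1,1-dimethylallyl isomer. The risk would be spread over several late steps instead of sitting in one.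

Key step: step 8

## Route

Step 1
Reactants: 1 ethyl glyoxylate; 2 O-[2-(trimethylsilyl)ethyl]hydroxylamine hydrochloride
Product: 3 ethyl (2E)-{[2-(trimethylsilyl)ethoxy]imino}acetate
Conditions: NaOAc, EtOH, rt
Reagents that add atoms: none
Why: Oxime ether condensation of the aldehyde with the O-alkylhydroxylamine; the E isomer is expected and its geometry has no consequence. The N–O bond of the target and its protecting group are brought in here in one piece.

Step 2
Reactants: 3; 4 3-bromo-1-(trimethylsilyl)prop-1-yne
Product: 6 ethyl (2RS)-2-{[2-(trimethylsilyl)ethoxy]amino}-5-(trimethylsilyl)pent-4-ynoate, via allenylzinc bromide 5 (not isolated)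
Conditions: Zn dust, THF, 0 °C to rt; then sat. aq NH4Cl
Reagents that add atoms: none
Why: Barbier-type addition of a propargyl/allenyl zinc reagent to the C=N bond of a glyoxylate oxime ether, which is activated by the ester group. The silyl-substituted allenylzinc 5 should react at its CH2 terminus (SE2′), so the homopropargyl product with intact C-silyl alkyne results; the new stereocentre is formed racemic and is erased in step 6.

Step 3
Reactants: 6; 7 N-(9-fluorenylmethoxycarbonyl)-L-alanyl chloride
Product: 8 ethyl (2RS)-2-{[N-(9-fluorenylmethoxycarbonyl)-L-alanyl][2-(trimethylsilyl)ethoxy]amino}-5-(trimethylsilyl)pent-4-ynoate (two diastereomers)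
Conditions: NaHCO3, CH2Cl2/H2O, 0 °C to rt
Reagents that add atoms: none
Why: N-Acylation of the weakly nucleophilic N-alkoxyamine needs an acid chloride; urethane-protected amino acid chlorides are stable acylating agents, and the two-phase hydrogencarbonate conditions avoid base-induced side reactions. The new amide places the alanine carbonyl (later C2) on the nitrogen that carries oxygen (later N1).

Step 4
Reactants: 8
Product: 10 (3S,6RS)-3-methyl-1-[2-(trimethylsilyl)ethoxy]-6-[3-(trimethylsilyl)prop-2-yn-1-yl]piperazine-2,5-dione, via free amine 9 (not isolated)
Conditions: piperidine, DMF, rt to 40 °C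
Reagents that add atoms: none
Why: Base-induced (E1cB) cleavage of the fluorenylmethyl carbamate frees the alanine nitrogen, which attacks the ethyl ester in a 6-exo-trig lactamisation. The tertiary N-alkoxy amide readily adopts the cis geometry that diketopiperazine closure needs, and the aprotic amine medium leaves the C-silyl alkyne untouched.

Step 5
Reactants: 10
Product: 12 (3S,6RS)-5-methoxy-3-methyl-1-[2-(trimethylsilyl)ethoxy]-6-[3-(trimethylsilyl)prop-2-yn-1-yl]-3,6-dihydropyrazin-2(1H)-one, via lactimium tetrafluoroborate 11 (not isolated)
Conditions: Me3OBF4, CH2Cl2, rt; then aq NaHCO3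
Reagents that add atoms: trimethyloxonium tetrafluoroborate, C[O+](C)C.F[B-](F)(F)F
Why: Meerwein O-methylation of the only secondary lactam (N4–H/C5=O) gives salt 11, which is deprotonated on work-up. The N1-alkoxy amide has no N–H and cannot give a neutral lactim ether, and this is what places the methoxy group on C5 and not on C2.

Step 6
Reactants: 12
Product: 13 5-methoxy-3-methyl-1-[2-(trimethylsilyl)ethoxy]-6-[3-(trimethylsilyl)prop-2-yn-1-yl]pyrazin-2(1H)-one
Conditions: DDQ, toluene, 60 °C
Reagents that add atoms: none
Why: Quinone dehydrogenation of a 3,6-dihydropyrazine (hydride abstraction from a ring C–H next to nitrogen, then proton loss), as known for lactim ethers of diketopiperazines; aromatisation of ring C is the driving force. Both sp3 stereocentres vanish.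

Step 7
Reactants: 14 2-bromo-6-iodoaniline; 15 tributyl(3-methylbut-2-en-1-yl)stannane
Product: 16 2-bromo-6-(3-methylbut-2-en-1-yl)aniline
Conditions: Pd(PPh3)4 (5 mol %), DMF, 80 °C
Reagents that add atoms: none
Why: Stille coupling; oxidative addition of zerovalent palladium is much faster at C–I than at C–Br. Allyl transfer from tin and reductive elimination at the less substituted allyl terminus should give the linear prenyl arene; the free amino group is tolerated.

Step 8
Reactants: 13; 16
Product: 17 5-methoxy-3-methyl-6-{[7-(3-methylbut-2-en-1-yl)-2-(trimethylsilyl)-1H-indol-3-yl]methyl}-1-[2-(trimethylsilyl)ethoxy]pyrazin-2(1H)-one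
Conditions: Pd[P(t-Bu)3]2 (5–10 mol %), Cy2NMe, 1,4-dioxane, 60–80 °C
Reagents that add atoms: none
Why: Larock heteroannulation: zerovalent palladium inserts into the C–Br bond of 16, the alkyne of 13 coordinates and undergoes syn-carbopalladation, the aniline nitrogen displaces bromide on divalent palladium to give a six-membered azapalladacycle, and C–N reductive elimination releases the indole and zerovalent palladium while the amine base takes up HBr. The closest known reaction type is the annulation of o-bromoanilines with silyl-capped propargyl amino acid derivatives, among them propargylated 2,5-dialkoxy-3,6-dihydropyrazines, under palladium/tri-tert-butylphosphine catalysis. Ring B is closed in a formal [3+2] mode, once at carbon (C3–C3a, intermolecular carbopalladation) and once at nitrogen (N1–C2, reductive elimination from the palladacycle); no stereocentre is formed. The regioselectivity of insertion is secured by the Me3Si group: the aryl group bonds to the alkyne carbon bearing the small CH2–pyrazinone (future C3) and palladium to the silyl-bearing carbon (future C2). Chemoselectivity for the alkyne over the prenyl alkene is secured because that alkene is trisubstituted and sits on the far side of the NH2 group, out of reach of the aryl–palladium bond. The acidic CH2 between alkyne and pyrazinone is protected against propargyl-to-allene isomerisation by using a tertiary amine at 60–80 °C instead of carbonate at 100 °C. The prenyl group ortho to NH2 becomes the C7 substituent without any reaction at that carbon, and the N-alkoxy group keeps the hydroxamate from binding palladium.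

Step 9
Reactants: 17
Product: 18 astepyrazinoxide [1-hydroxy-5-methoxy-3-methyl-6-{[7-(3-methylbut-2-en-1-yl)-1H-indol-3-yl]methyl}pyrazin-2(1H)-one]
Conditions: Bu4NF, THF, 0 to 50 °C; then dilute aq HCl to pH 4
Reagents that add atoms: none
Why: Fluoride attacks both silicon atoms: the 2-(trimethylsilyl)ethyl group fragments to ethene and fluorotrimethylsilane, and the 2-silylindole undergoes protodesilylation. The hydroxamate oxygen of a 1-hydroxypyrazinone is about as good a leaving group as a carboxylate, so the group should behave like a 2-(trimethylsilyl)ethyl ester. No acid strong enough to protonate the alkene, no hydrogen and no oxidant meets prenyl, indole or the N–O bond.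

## Compound list

1 | ethyl glyoxylate | CCOC(=O)C=O | starting material
2 | O-[2-(trimethylsilyl)ethyl]hydroxylamine hydrochloride | Cl.NOCC[Si](C)(C)C | starting material
3 | ethyl (2E)-{[2-(trimethylsilyl)ethoxy]imino}acetate | CCOC(=O)/C=N/OCC[Si](C)(C)C | intermediate
4 | 3-bromo-1-(trimethylsilyl)prop-1-yne | C[Si](C)(C)C#CCBr | starting material
5 | bromo[1-(trimethylsilyl)propa-1,2-dien-1-yl]zinc (allenylzinc bromide) | C=C=C([Zn]Br)[Si](C)(C)C | intermediate (not isolated)
6 | ethyl (2RS)-2-{[2-(trimethylsilyl)ethoxy]amino}-5-(trimethylsilyl)pent-4-ynoate | CCOC(=O)C(CC#C[Si](C)(C)C)NOCC[Si](C)(C)C | intermediate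
7 | N-(9-fluorenylmethoxycarbonyl)-L-alanyl chloride | C[C@H](NC(=O)OCC1c2ccccc2-c2ccccc12)C(Cl)=O | starting material
8 | ethyl (2RS)-2-{[N-(9-fluorenylmethoxycarbonyl)-L-alanyl][2-(trimethylsilyl)ethoxy]amino}-5-(trimethylsilyl)pent-4-ynoate | CCOC(=O)C(CC#C[Si](C)(C)C)N(OCC[Si](C)(C)C)C(=O)[C@H](C)NC(=O)OCC1c2ccccc2-c2ccccc12 | intermediate
9 | ethyl (2RS)-2-{(L-alanyl)[2-(trimethylsilyl)ethoxy]amino}-5-(trimethylsilyl)pent-4-ynoate (free amine) | CCOC(=O)C(CC#C[Si](C)(C)C)N(OCC[Si](C)(C)C)C(=O)[C@H](C)N | intermediate (not isolated)
10 | (3S,6RS)-3-methyl-1-[2-(trimethylsilyl)ethoxy]-6-[3-(trimethylsilyl)prop-2-yn-1-yl]piperazine-2,5-dione | O=C1N[C@@H](C)C(=O)N(OCC[Si](C)(C)C)C1CC#C[Si](C)(C)C | intermediate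
11 | N4-protonated form of 12 as its tetrafluoroborate (lactimium tetrafluoroborate) | COC1=[NH+][C@@H](C)C(=O)N(OCC[Si](C)(C)C)C1CC#C[Si](C)(C)C.F[B-](F)(F)F | intermediate (not isolated)
12 | (3S,6RS)-5-methoxy-3-methyl-1-[2-(trimethylsilyl)ethoxy]-6-[3-(trimethylsilyl)prop-2-yn-1-yl]-3,6-dihydropyrazin-2(1H)-one | COC1=N[C@@H](C)C(=O)N(OCC[Si](C)(C)C)C1CC#C[Si](C)(C)C | intermediate
13 | 5-methoxy-3-methyl-1-[2-(trimethylsilyl)ethoxy]-6-[3-(trimethylsilyl)prop-2-yn-1-yl]pyrazin-2(1H)-one | COc1nc(C)c(=O)n(OCC[Si](C)(C)C)c1CC#C[Si](C)(C)C | intermediate
14 | 2-bromo-6-iodoaniline | Nc1c(Br)cccc1I | starting material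
15 | tributyl(3-methylbut-2-en-1-yl)stannane | CCCC[Sn](CCCC)(CCCC)CC=C(C)C | starting material
16 | 2-bromo-6-(3-methylbut-2-en-1-yl)aniline | Nc1c(Br)cccc1CC=C(C)C | intermediate
17 | 5-methoxy-3-methyl-6-{[7-(3-methylbut-2-en-1-yl)-2-(trimethylsilyl)-1H-indol-3-yl]methyl}-1-[2-(trimethylsilyl)ethoxy]pyrazin-2(1H)-one | COc1nc(C)c(=O)n(OCC[Si](C)(C)C)c1Cc1c([Si](C)(C)C)[nH]c2c(CC=C(C)C)cccc12 | intermediate
18 | astepyrazinoxide, 1-hydroxy-5-methoxy-3-methyl-6-{[7-(3-methylbut-2-en-1-yl)-1H-indol-3-yl]methyl}pyrazin-2(1H)-one | COc1nc(C)c(=O)n(O)c1Cc1c[nH]c2c(CC=C(C)C)cccc12 | target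

## Step count and risk

Total step count: 9. Longest linear sequence: 8 steps (steps 1 to 6, 8 and 9, from 1); step 7 is a one-step side branch.

Step 8 (key step). The most likely failures are:
- base-induced isomerisation of the propargylic CH2 of 13 to the allene before insertion;
- slow turnover, because the aniline is flanked by two ortho groups and the pyrazinone nitrogen can hold palladium;
- erosion of the insertion regiochemistry.

The fallback sets out from 13 and 16 and returns at 18. It closes ring B by a different mode, an intramolecular Heck reaction of an enamine. The alkyne terminus of 13 is freed with K2CO3 in MeOH to give 5-methoxy-3-methyl-6-(prop-2-yn-1-yl)-1-[2-(trimethylsilyl)ethoxy]pyrazin-2(1H)-one F1. Anti-Markovnikov hydration by hydroboration with dicyclohexylborane and oxidation with NaBO3·4H2O gives 3-{3-methoxy-5-methyl-6-oxo-1-[2-(trimethylsilyl)ethoxy]-1,6-dihydropyrazin-2-yl}propanal F2. The known palladium-catalysed annulation of o-haloanilines with aldehydes (Pd(OAc)2, a bulky biarylphosphine, DABCO, DMF, 85–100 °C) condenses F2 with 16 to the enamine and forms the C3–C3a bond. This gives 5-methoxy-3-methyl-6-{[7-(3-methylbut-2-en-1-yl)-1H-indol-3-yl]methyl}-1-[2-(trimethylsilyl)ethoxy]pyrazin-2(1H)-one F3, which carries no silyl group on C2. Bu4NF in THF then removes the 2-(trimethylsilyl)ethyl group and gives 18.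

Step 6. The most likely failure is hydride abstraction at the propargylic CH2 instead of the ring C–H bonds, or incomplete dehydrogenation followed by over-oxidation on forcing. The fallback sets out from 12 and returns at 13. Deprotonation at C3, the C–H flanked by C2=O and N4=C5, with LiN(SiMe3)2 in THF at −78 °C and chlorination with hexachloroethane should give (3RS,6RS)-3-chloro-5-methoxy-3-methyl-1-[2-(trimethylsilyl)ethoxy]-6-[3-(trimethylsilyl)prop-2-yn-1-yl]-3,6-dihydropyrazin-2(1H)-one F4. DBU then removes HCl in a 1,4-elimination (C6–H and C3–Cl) and gives 13. The oxidation level is thus raised by enolate halogenation and elimination, with no hydride acceptor present.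

Step 2. The most likely failures are transfer of the allenyl instead of the propargyl terminus to the C=N carbon, sluggish addition to the oxime ether, or reductive cleavage of the N–O bond by zinc. The fallback sets out from 1 and 4, uses 2, and returns at 6. The zinc reagent 5 is added to the far more electrophilic aldehyde group of 1 to give ethyl (2RS)-2-hydroxy-5-(trimethylsilyl)pent-4-ynoate F5. Tf2O and 2,6-lutidine in CH2Cl2 at −78 °C convert it into ethyl (2RS)-2-{[(trifluoromethyl)sulfonyl]oxy}-5-(trimethylsilyl)pent-4-ynoate F6. SN2 displacement of the triflate by the free base of 2 gives 6. The C–N bond is then made by substitution, and the N–O bond never meets zinc.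

Step 7. The most likely failure is transfer of the prenyl group through its substituted terminus (branched 1,1-dimethylallyl arene) or migration of the double bond into conjugation by a palladium hydride. The fallback sets out from 14 and returns at 16. Stille coupling of 14 with allyltributylstannane (Pd(PPh3)4, DMF, 80 °C), which has no regiochemical ambiguity, gives 2-bromo-6-(prop-2-en-1-yl)aniline F7. Cross-metathesis with an excess of 2-methylbut-2-ene and second-generation Grubbs catalyst in CH2Cl2 at 40 °C converts the allyl into the prenyl group and gives 16.

## Further compounds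

F1 | step 8 | 5-methoxy-3-methyl-6-(prop-2-yn-1-yl)-1-[2-(trimethylsilyl)ethoxy]pyrazin-2(1H)-one | COc1nc(C)c(=O)n(OCC[Si](C)(C)C)c1CC#C
F2 | step 8 | 3-{3-methoxy-5-methyl-6-oxo-1-[2-(trimethylsilyl)ethoxy]-1,6-dihydropyrazin-2-yl}propanal | COc1nc(C)c(=O)n(OCC[Si](C)(C)C)c1CCC=O
F3 | step 8 | 5-methoxy-3-methyl-6-{[7-(3-methylbut-2-en-1-yl)-1H-indol-3-yl]methyl}-1-[2-(trimethylsilyl)ethoxy]pyrazin-2(1H)-one | COc1nc(C)c(=O)n(OCC[Si](C)(C)C)c1Cc1c[nH]c2c(CC=C(C)C)cccc12
F4 | step 6 | (3RS,6RS)-3-chloro-5-methoxy-3-methyl-1-[2-(trimethylsilyl)ethoxy]-6-[3-(trimethylsilyl)prop-2-yn-1-yl]-3,6-dihydropyrazin-2(1H)-one | COC1=NC(C)(Cl)C(=O)N(OCC[Si](C)(C)C)C1CC#C[Si](C)(C)C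
F5 | step 2 | ethyl (2RS)-2-hydroxy-5-(trimethylsilyl)pent-4-ynoate | CCOC(=O)C(O)CC#C[Si](C)(C)C
F6 | step 2 | ethyl (2RS)-2-{[(trifluoromethyl)sulfonyl]oxy}-5-(trimethylsilyl)pent-4-ynoate | CCOC(=O)C(OS(=O)(=O)C(F)(F)F)CC#C[Si](C)(C)C
F7 | step 7 | 2-bromo-6-(prop-2-en-1-yl)aniline | Nc1c(Br)cccc1CC=C
A1 | alternative 1 | 7-(3-methylbut-2-en-1-yl)-1H-indole | CC(C)=CCc1cccc2cc[nH]c12
A2 | alternative 1 | N,N-dimethyl-1-[7-(3-methylbut-2-en-1-yl)-1H-indol-3-yl]methanamine | CN(C)Cc1c[nH]c2c(CC=C(C)C)cccc12
A3 | alternative 1 | methyl (2RS)-3-[7-(3-methylbut-2-en-1-yl)-1H-indol-3-yl]-2-{[2-(trimethylsilyl)ethoxy]amino}propanoate | COC(=O)C(Cc1c[nH]c2c(CC=C(C)C)cccc12)NOCC[Si](C)(C)C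
A4 | alternative 1 | 3-methyl-6-{[7-(3-methylbut-2-en-1-yl)-1H-indol-3-yl]methyl}-1-[2-(trimethylsilyl)ethoxy]piperazine-2,5-dione (diastereomer mixture) | CC1NC(=O)C(Cc2c[nH]c3c(CC=C(C)C)cccc23)N(OCC[Si](C)(C)C)C1=O
A5 | alternative 2 | (S)-2-amino-N-hydroxypropanamide | C[C@H](N)C(=O)NO
A6 | alternative 2 | methyl 3-[7-(3-methylbut-2-en-1-yl)-1H-indol-3-yl]-2-oxopropanoate | COC(=O)C(=O)Cc1c[nH]c2c(CC=C(C)C)cccc12
A7 | alternative 2 | 1-hydroxy-3-methyl-5-{[7-(3-methylbut-2-en-1-yl)-1H-indol-3-yl]methyl}pyrazine-2,6(1H,3H)-dione (racemic) | CC1N=C(Cc2c[nH]c3c(CC=C(C)C)cccc23)C(=O)N(O)C1=O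
A8 | alternative 3 | 6-(1H-indol-3-ylmethyl)-5-methoxy-3-methyl-1-[2-(trimethylsilyl)ethoxy]pyrazin-2(1H)-one | COc1nc(C)c(=O)n(OCC[Si](C)(C)C)c1Cc1c[nH]c2ccccc12
A9 | alternative 3 | 5-methoxy-3-methyl-6-{[7-(4,4,5,5-tetramethyl-1,3,2-dioxaborolan-2-yl)-1H-indol-3-yl]methyl}-1-[2-(trimethylsilyl)ethoxy]pyrazin-2(1H)-one | COc1nc(C)c(=O)n(OCC[Si](C)(C)C)c1Cc1c[nH]c2c(B3OC(C)(C)C(C)(C)O3)cccc12
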